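**Plan**
- Retrosynthesis: after removal of six benzyl ethers and a bromine block at C8 of the lower unit, one retro-step cuts both the interflavan C4–C6' bond and the C2–C3 bond of the upper pyran ring. A second cut at O1–C2 leads back to 5-(benzyloxy)-2-ethenylphenol, 4-(benzyloxy)benzaldehyde and (−)-epiafzelechin.
- Enabling feature: in the upper unit O1 sits on C8a, ortho to the benzylic carbon C4, and the 7-oxygen is para to C4a. An aryl oxocarbenium O1=C2 with an ortho vinyl group C4=C3 is therefore a 2-oxonia-hexatriene; closing C2–C3 gives a C4 cation stabilised by both oxygens.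
- Forward: the vinylphenol (Wittig) is joined to the aldehyde as a benzotriazolyl N,O-acetal; the lower unit is benzylated and brominated at C8. The cascade then builds the upper pyran ring and joins the two flavan units in one operation; hydrogenolysis finishes.
- Stereochemistry: lower C2/C3 come unchanged from (−)-epiafzelechin. Upper C2 is set in the ring closure by a chiral counter-anion. Upper C4 follows from C2 (pseudo-axial capture of the cation, 2,4-trans). The C6 linkage is enforced by the bromine at C8.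

Key step: step 7

Assumption: (−)-epiafzelechin (6) is taken as a purchasable, enantiopure chiral-pool compound.

**Step 1**
Reactants: 1 4-(benzyloxy)-2-hydroxybenzaldehyde
Product: 2 5-(benzyloxy)-2-ethenylphenol
Conditions: Ph3PCH3Br (2.3 equiv), KOtBu (2.2 equiv), THF, 0 °C to rt; used promptly
Reagents that add atoms: methyltriphenylphosphonium bromide, C[P+](c1ccccc1)(c1ccccc1)c1ccccc1.[Br-]
Why: Wittig methylenation of a salicylaldehyde, in which the extra equivalent of base is taken up by the phenol and the phenoxide does not interfere.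

**Step 2**
Reactants: 3 4-(benzyloxy)benzaldehyde
Product: 4 1-{[4-(benzyloxy)phenyl](chloro)methyl}-1H-benzotriazole (racemic)
Conditions: 1H-benzotriazole, SOCl2, toluene, rt to 50 °C; volatiles removed, crude solid used
Reagents that add atoms: 1H-benzotriazole, c1ccc2[nH]nnc2c1; thionyl chloride, O=S(Cl)Cl
Why: Known condensation of an aldehyde with benzotriazole to the hemiaminal and its chlorination, giving an α-chloroalkyl benzotriazole whose racemic centre is destroyed later.

**Step 3**
Reactants: 2 5-(benzyloxy)-2-ethenylphenol; 4 1-{[4-(benzyloxy)phenyl](chloro)methyl}-1H-benzotriazole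
Product: 5 1-{[5-(benzyloxy)-2-ethenylphenoxy][4-(benzyloxy)phenyl]methyl}-1H-benzotriazole (racemic)
Conditions: NaH, THF, 0 °C; then 4, −20 °C to rt; chromatography on Et3N-deactivated silica
Reagents that add atoms: none
Why: Williamson-type O-alkylation of a sodium phenoxide by an α-chloroalkyl benzotriazole, a known route to bench-stable α-aryloxyalkyl benzotriazoles; the acetal-type carbon is formed racemic, which is immaterial because it becomes planar in step 7.

**Step 4**
Reactants: 6 (−)-epiafzelechin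
Product: 7 (2R,3R)-5,7-bis(benzyloxy)-2-[4-(benzyloxy)phenyl]-3,4-dihydro-2H-chromen-3-ol
Conditions: BnBr (3.3 equiv), K2CO3, DMF, 0 °C to rt
Reagents that add atoms: benzyl bromide, BrCc1ccccc1
Why: Williamson benzylation of the three phenols (K2CO3 does not deprotonate the secondary 3-OH), leaving C2 and C3 untouched.

**Step 5**
Reactants: 7 (2R,3R)-5,7-bis(benzyloxy)-2-[4-(benzyloxy)phenyl]-3,4-dihydro-2H-chromen-3-ol
Product: 8 (2R,3R)-5,7-bis(benzyloxy)-2-[4-(benzyloxy)phenyl]-8-bromo-3,4-dihydro-2H-chromen-3-ol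
Conditions: N-bromosuccinimide (1.0 equiv), CH2Cl2, −78 to −40 °C
Reagents that add atoms: N-bromosuccinimide, O=C1CCC(=O)N1Br
Why: Electrophilic aromatic bromination, which in 5,7-dialkoxyflavan-3-ols is known to favour C8 of ring A, while the mono-alkoxy ring B is far less activated.

**Step 6**
Reactants: 8 (2R,3R)-5,7-bis(benzyloxy)-2-[4-(benzyloxy)phenyl]-8-bromo-3,4-dihydro-2H-chromen-3-ol
Product: 9 (2R,3R)-3,5,7-tris(benzyloxy)-2-[4-(benzyloxy)phenyl]-8-bromo-3,4-dihydro-2H-chromene
Conditions: NaH, BnBr, n-Bu4NI (cat.), DMF, 0 °C to rt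
Reagents that add atoms: benzyl bromide, BrCc1ccccc1
Why: Williamson etherification of the secondary alkoxide, which keeps the 3-OH from acting as an O-nucleophile towards the cation in step 7.

**Step 7**
Reactants: 5 1-{[5-(benzyloxy)-2-ethenylphenoxy][4-(benzyloxy)phenyl]methyl}-1H-benzotriazole; 9 (2R,3R)-3,5,7-tris(benzyloxy)-2-[4-(benzyloxy)phenyl]-8-bromo-3,4-dihydro-2H-chromene
Product: 12 (2R,3R)-3,5,7-tris(benzyloxy)-6-{(2S,4R)-7-(benzyloxy)-2-[4-(benzyloxy)phenyl]-3,4-dihydro-2H-chromen-4-yl}-2-[4-(benzyloxy)phenyl]-8-bromo-3,4-dihydro-2H-chromene, via aryl oxocarbenium ion 10 (not isolated), via 2-arylchroman-4-yl cation 11 (not isolated)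
Conditions: chiral BINOL-derived imidodiphosphorimidate Brønsted acid (3,3'-aryl = 3,5-(CF3)2C6H3, N-SO2CF3; 10 mol %), 9 (1.5 equiv), CH2Cl2, −78 to −40 °C, high dilution in 5
Reagents that add atoms: none
Why: Proposed new method: protonation of the benzotriazolyl group of 5 expels 1H-benzotriazole (a non-donor leaving group, so only the aryl oxocarbenium 10 can form) and leaves 10 paired with the chiral anion; 10 is a 2-oxonia-hexatriene (O1=C2, C8a=C4a, C4=C3) that closes the upper pyran ring by 6-endo-trig cation–olefin (Prins-type, disrotatory 6π) attack of the vinyl terminus C3 on C2, giving cation 11 stabilised by O1 (ortho) and the 7-benzyloxy group (para). The closest known reaction types are the confined-acid-catalysed asymmetric Prins cyclisation of aldehydes with homoallylic alcohols and the Prins/Friedel–Crafts cascade to 4-aryltetrahydropyrans; an aryl oxocarbenium with a conjugated ortho-vinyl group has not been used this way. C2 (S) is set in the ring closure by the chiral counter-anion, which shields one enantiotopic face of the oxocarbenium carbon; 10 has no other stereocontrol element, so the acid antipode that delivers 2S is the one used. C4 (R) is set by substrate control: arene 9 adds pseudo-axially to the half-chair of 11 with the 2-aryl group equatorial, on the face opposite that group, as in the known couplings of flavan-4-ols with phenols, which should favour the 2,4-trans unit. The step needs 6-endo over 5-exo closure (secured by the benzylic, doubly oxygen-stabilised cation), ring closure ahead of intermolecular arylation of 10 (secured by intramolecularity and the hindered nucleophile), and C6 over C8 attack on the lower unit (secured by the bromine at C8, which leaves C6 as the only free position of that ring).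

**Step 8**
Reactants: 12 (2R,3R)-3,5,7-tris(benzyloxy)-6-{(2S,4R)-7-(benzyloxy)-2-[4-(benzyloxy)phenyl]-3,4-dihydro-2H-chromen-4-yl}-2-[4-(benzyloxy)phenyl]-8-bromo-3,4-dihydro-2H-chromene
Product: 13 (2R,3R)-6-[(2S,4R)-7-hydroxy-2-(4-hydroxyphenyl)-3,4-dihydro-2H-chromen-4-yl]-2-(4-hydroxyphenyl)-3,4-dihydro-2H-chromene-3,5,7-triol
Conditions: H2 (1 atm), Pd(OH)2/C, NaHCO3 (solid, 1.5 equiv), THF/MeOH, rt
Reagents that add atoms: none
Why: Hydrogenolysis of the six benzyl ethers with concurrent hydrodebromination of the aryl bromide, with bicarbonate buffering the HBr so that the acid-labile interflavan bond and the benzylic pyran C–O bonds should survive and no stereocentre is touched.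

**Compound list**
1 | 4-(benzyloxy)-2-hydroxybenzaldehyde | O=Cc1ccc(OCc2ccccc2)cc1O | starting material
2 | 5-(benzyloxy)-2-ethenylphenol | C=Cc1ccc(OCc2ccccc2)cc1O | intermediate
3 | 4-(benzyloxy)benzaldehyde | O=Cc1ccc(OCc2ccccc2)cc1 | starting material
4 | 1-{[4-(benzyloxy)phenyl](chloro)methyl}-1H-benzotriazole (racemic) | ClC(c1ccc(OCc2ccccc2)cc1)n1nnc2ccccc12 | intermediate
5 | 1-{[5-(benzyloxy)-2-ethenylphenoxy][4-(benzyloxy)phenyl]methyl}-1H-benzotriazole (racemic) | C=Cc1ccc(OCc2ccccc2)cc1OC(c1ccc(OCc2ccccc2)cc1)n1nnc2ccccc12 | intermediate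
6 | (−)-epiafzelechin, (2R,3R)-2-(4-hydroxyphenyl)-3,4-dihydro-2H-chromene-3,5,7-triol | O[C@@H]1Cc2c(O)cc(O)cc2O[C@@H]1c1ccc(O)cc1 | starting material
7 | (2R,3R)-5,7-bis(benzyloxy)-2-[4-(benzyloxy)phenyl]-3,4-dihydro-2H-chromen-3-ol | O[C@@H]1Cc2c(OCc3ccccc3)cc(OCc3ccccc3)cc2O[C@@H]1c1ccc(OCc2ccccc2)cc1 | intermediate
8 | (2R,3R)-5,7-bis(benzyloxy)-2-[4-(benzyloxy)phenyl]-8-bromo-3,4-dihydro-2H-chromen-3-ol | O[C@@H]1Cc2c(OCc3ccccc3)cc(OCc3ccccc3)c(Br)c2O[C@@H]1c1ccc(OCc2ccccc2)cc1 | intermediate
9 | (2R,3R)-3,5,7-tris(benzyloxy)-2-[4-(benzyloxy)phenyl]-8-bromo-3,4-dihydro-2H-chromene | c1ccccc1CO[C@@H]1Cc2c(OCc3ccccc3)cc(OCc3ccccc3)c(Br)c2O[C@@H]1c1ccc(OCc2ccccc2)cc1 | intermediate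
10 | {[4-(benzyloxy)phenyl]methylidene}[5-(benzyloxy)-2-ethenylphenyl]oxonium (aryl oxocarbenium ion) | C=Cc1ccc(OCc2ccccc2)cc1[O+]=Cc1ccc(OCc2ccccc2)cc1 | intermediate
11 | (2S)-7-(benzyloxy)-2-[4-(benzyloxy)phenyl]-3,4-dihydro-2H-chromen-4-ylium | c1ccccc1COc1ccc([C@@H]2C[CH+]c3ccc(OCc4ccccc4)cc3O2)cc1 | intermediate
12 | (2R,3R)-3,5,7-tris(benzyloxy)-6-{(2S,4R)-7-(benzyloxy)-2-[4-(benzyloxy)phenyl]-3,4-dihydro-2H-chromen-4-yl}-2-[4-(benzyloxy)phenyl]-8-bromo-3,4-dihydro-2H-chromene | C(c1ccccc1)Oc1ccc([C@@H]2C[C@@H](c3c(OCc5ccccc5)c(Br)c4c(c3OCc3ccccc3)C[C@@H](OCc3ccccc3)[C@@H](c3ccc(OCc5ccccc5)cc3)O4)c3ccc(OCc4ccccc4)cc3O2)cc1 | intermediate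
13 | (2R,3R)-6-[(2S,4R)-7-hydroxy-2-(4-hydroxyphenyl)-3,4-dihydro-2H-chromen-4-yl]-2-(4-hydroxyphenyl)-3,4-dihydro-2H-chromene-3,5,7-triol | Oc1ccc([C@@H]2C[C@@H](c3c(O)cc4c(c3O)C[C@@H](O)[C@@H](c3ccc(O)cc3)O4)c3ccc(O)cc3O2)cc1 | target

**Step count**
Total: 8 steps. Longest linear sequence: 5 steps (steps 4, 5, 6, 7, 8).

**Steps most likely to fail**

Step 7 (Proposed new method). The counter-anion may discriminate the two faces of the achiral oxocarbenium ion poorly, or intermolecular arylation and oligomerisation of the cations may outrun ring closure and capture. The fallback uses known chemistry and sets out from 3. Claisen–Schmidt condensation of 3 with commercial 1-[4-(benzyloxy)-2-hydroxyphenyl]ethan-1-one (CC(=O)c1ccc(OCc2ccccc2)cc1O; KOH, EtOH) should give (E)-1-[4-(benzyloxy)-2-hydroxyphenyl]-3-[4-(benzyloxy)phenyl]prop-2-en-1-one F1. Oxa-Michael ring closure (NaOAc, EtOH, reflux) should give racemic 7-(benzyloxy)-2-[4-(benzyloxy)phenyl]-2,3-dihydro-4H-chromen-4-one F2. Asymmetric transfer hydrogenation under kinetic resolution (RuCl(p-cymene)[TsDPEN], the antipode that reduces the (2S)-ketone; HCO2H/Et3N) should give (2S,4S)-7-(benzyloxy)-2-[4-(benzyloxy)phenyl]-3,4-dihydro-2H-chromen-4-ol F3, separated from the unreacted (2R)-ketone. Ionisation of F3 with Me3SiOTf in CH2Cl2 at −78 °C in the presence of 9 passes through the same cation 11 and comes back to the route at 12.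

Step 3. The readily ionising chloride 4 may C-alkylate or polymerise the electron-rich vinylphenoxide, or the product may ionise and cyclise during isolation. The fallback reverses the order of operations and sets out from 1 and 4. The sodium phenoxide of aldehyde 1 (NaH, THF), which is less C-nucleophilic and carries no vinyl group, is O-alkylated with 4 to give 4-(benzyloxy)-2-{(1H-benzotriazol-1-yl)[4-(benzyloxy)phenyl]methoxy}benzaldehyde F4. Wittig methylenation of F4 (Ph3PCH3Br, KOtBu, THF, 0 °C) then comes back to the route at 5.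

Step 8. The HBr liberated during hydrodebromination may acidify the medium and cleave or scramble the interflavan bond, or bromide may poison the catalyst and leave benzyl ethers uncleaved. The fallback removes the halogen first and sets out from 12. Bromine–lithium exchange (n-BuLi, THF, −78 °C) and protonation (MeOH) should give (2R,3R)-3,5,7-tris(benzyloxy)-6-{(2S,4R)-7-(benzyloxy)-2-[4-(benzyloxy)phenyl]-3,4-dihydro-2H-chromen-4-yl}-2-[4-(benzyloxy)phenyl]-3,4-dihydro-2H-chromene F5. Neutral hydrogenolysis of F5 (H2, Pd(OH)2/C, THF/MeOH) then comes back to the route at 13.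

**Further compounds**
F1 | step 7 | (E)-1-[4-(benzyloxy)-2-hydroxyphenyl]-3-[4-(benzyloxy)phenyl]prop-2-en-1-one | O=C(/C=C/c1ccc(OCc2ccccc2)cc1)c1ccc(OCc2ccccc2)cc1O
F2 | step 7 | racemic 7-(benzyloxy)-2-[4-(benzyloxy)phenyl]-2,3-dihydro-4H-chromen-4-one | O=C1CC(c2ccc(OCc3ccccc3)cc2)Oc2cc(OCc3ccccc3)ccc12
F3 | step 7 | (2S,4S)-7-(benzyloxy)-2-[4-(benzyloxy)phenyl]-3,4-dihydro-2H-chromen-4-ol | c1ccccc1COc1ccc([C@@H]2C[C@H](O)c3ccc(OCc4ccccc4)cc3O2)cc1
F4 | step 3 | 4-(benzyloxy)-2-{(1H-benzotriazol-1-yl)[4-(benzyloxy)phenyl]methoxy}benzaldehyde (racemic) | O=Cc1ccc(OCc2ccccc2)cc1OC(c1ccc(OCc2ccccc2)cc1)n1nnc2ccccc12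
F5 | step 8 | (2R,3R)-3,5,7-tris(benzyloxy)-6-{(2S,4R)-7-(benzyloxy)-2-[4-(benzyloxy)phenyl]-3,4-dihydro-2H-chromen-4-yl}-2-[4-(benzyloxy)phenyl]-3,4-dihydro-2H-chromene | C(c1ccccc1)Oc1ccc([C@@H]2C[C@@H](c3c(OCc5ccccc5)cc4c(c3OCc3ccccc3)C[C@@H](OCc3ccccc3)[C@@H](c3ccc(OCc5ccccc5)cc3)O4)c3ccc(OCc4ccccc4)cc3O2)cc1
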